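**Assumption:** jaspaquinol has no stereocentres (it is achiral), so "single enantiomer" reduces to controlling the two E-trisubstituted alkenes. Chain numbering used below: ArC1'H2–C2'H=C3'(Me)–C4'H2–C5'H2–C6'H=C7'(Me)–C8'H2–C9'H2–ring.

## Retrosynthetic overview

1. Target 10 ⇐ quinone 9 ⇐ dimethyl ether 8 (oxidative demethylation, then reduction).
2. 8 is cut in the middle of the chain at C5'–C6' (sp3–sp2 Negishi coupling) into alkenyl iodide 3 and the homoallylzinc from bromide 7. The usual aryl–allyl bond is not disconnected.
3. Both E-alkenes are made by Zr-catalysed syn-methylalumination of terminal alkynes. For 6, the alkenylalane is trapped directly with benzyl chloride 5 under Ni(0), so the arene enters as a benzyl electrophile and the ArCH2–CH= bond and the C2'=C3' geometry are formed in one pot.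
4. Alkyne 2 comes from dihydro-β-ionone 1 (methyl ketone → terminal alkyne).
5. No ring is constructed: the cyclohexene is bought in 1 and the arene in 5.

## Route

**Step 1**
Reactants: 1, dihydro-β-ionone [4-(2,6,6-trimethylcyclohex-1-en-1-yl)butan-2-one]
Product: 2, 2-(but-3-yn-1-yl)-1,3,3-trimethylcyclohex-1-ene
Conditions: LDA (1.05 equiv), THF, −78 °C; ClP(O)(OEt)2, −78 °C → rt; then LDA (2.3 equiv), −78 °C → rt; H2O quench
Reagents that add atoms: none (the diethyl phosphate group is eliminated)
Why: Negishi methyl ketone → terminal alkyne protocol: kinetic deprotonation at CH3, O-phosphorylation, then LDA-induced elimination of the enol phosphate to the acetylide, which protects the product from alkyne/allene isomerisation.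

**Step 2**
Reactants: 2, 2-(but-3-yn-1-yl)-1,3,3-trimethylcyclohex-1-ene
Product: 3, 2-[(3E)-4-iodo-3-methylbut-3-en-1-yl]-1,3,3-trimethylcyclohex-1-ene
Conditions: Me3Al (2 equiv), Cp2ZrCl2 (0.25 equiv), CH2Cl2, 0 °C → rt; then I2, THF, −30 → 0 °C
Reagents that add atoms: trimethylaluminium, C[Al](C)C (the C7' methyl); iodine, II
Why: Negishi Zr-catalysed methylalumination adds Me and Al syn across the terminal alkyne with Al at the terminus, and iodinolysis with retention gives the E-iodide; the tetrasubstituted ring alkene is inert.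

**Step 3 (key step)**
Reactants: 4, tert-butyl(but-3-yn-1-yloxy)dimethylsilane; 5, 2-(chloromethyl)-1,4-dimethoxybenzene (2,5-dimethoxybenzyl chloride)
Product: 6, tert-butyl{[(3E)-5-(2,5-dimethoxyphenyl)-3-methylpent-3-en-1-yl]oxy}dimethylsilane
Conditions: 4, Me3Al (2 equiv), Cp2ZrCl2 (0.25 equiv), CH2Cl2, 0 °C → rt; evaporate volatiles, THF; then 5 (0.9 equiv), NiCl2(PPh3)2 (3 mol %)/n-BuLi (6 mol %), rt
Reagents that add atoms: trimethylaluminium, C[Al](C)C (the C3' methyl); the benzyl unit comes from reactant 5
Why: Syn-methylalumination followed by Ni(0)-catalysed alkenylalane–benzyl chloride cross-coupling (Negishi/Lipshutz type) proceeds with retention, so the benzyl group ends up cis to the new methyl (E); TBS and aryl methyl ethers tolerate Me3Al at rt.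

**Step 4**
Reactants: 6, the TBS ether from step 3
Product: 7, 2-[(2E)-5-bromo-3-methylpent-2-en-1-yl]-1,4-dimethoxybenzene
Conditions: Ph3PBr2 (1.3 equiv, preformed with slight excess PPh3), CH2Cl2, 0 °C → rt
Reagents that add atoms: triphenylphosphine dibromide, BrP(Br)(c1ccccc1)(c1ccccc1)c1ccccc1
Why: Direct silyl ether → bromide conversion (Appel-type): the oxygen is transferred to phosphorus, TBSBr is lost and bromide displaces at the primary carbon under neutral conditions, leaving the alkene and arene untouched because no free Br2 is present.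

**Step 5 (fragment union)**
Reactants: 7, the homoallylic bromide (1.3 equiv); 3, the E-alkenyl iodide (1.0 equiv)
Product: 8, 2-[(2E,6E)-3,7-dimethyl-9-(2,6,6-trimethylcyclohex-1-en-1-yl)nona-2,6-dien-1-yl]-1,4-dimethoxybenzene
Conditions: 7, Mg, THF, rt; ZnBr2, 0 °C; then 3, PdCl2(DPEphos) (3 mol %), THF, rt
Reagents that add atoms: none
Why: Negishi homoallylzinc–alkenyl iodide coupling (the classic 1,5-diene synthesis): oxidative addition and reductive elimination retain the iodide geometry, and the primary alkylzinc couples faster than β-hydride elimination; keeping the organometallic at or below rt avoids E/Z scrambling via cyclopropylcarbinyl equilibration.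

**Step 6**
Reactants: 8, the dimethyl ether
Product: 9, 2-[(2E,6E)-3,7-dimethyl-9-(2,6,6-trimethylcyclohex-1-en-1-yl)nona-2,6-dien-1-yl]cyclohexa-2,5-diene-1,4-dione
Conditions: CAN (2.5 equiv), MeCN/CH2Cl2/H2O, 0 °C, 20 min
Reagents that add atoms: water, O (the quinone oxygens come from water; the methoxy groups leave as MeOH)
Why: CAN oxidative demethylation of a 1,4-dimethoxyarene via the arene radical cation is fast at 0 °C and well precedented on polyprenyl dimethoxybenzenes without attack on isolated tri- or tetrasubstituted alkenes.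

**Step 7**
Reactants: 9, the quinone
Product: 10, jaspaquinol, 2-[(2E,6E)-3,7-dimethyl-9-(2,6,6-trimethylcyclohex-1-en-1-yl)nona-2,6-dien-1-yl]benzene-1,4-diol
Conditions: aq. Na2S2O4 (excess), Et2O/H2O, rt, under Ar
Reagents that add atoms: none
Why: Dithionite reduces the quinone to the hydroquinone and nothing else in the molecule is reducible; the product is air-sensitive and is handled under argon.

## Compound list

1 | dihydro-β-ionone, 4-(2,6,6-trimethylcyclohex-1-en-1-yl)butan-2-one | CC(=O)CCC1=C(C)CCCC1(C)C | starting material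
2 | 2-(but-3-yn-1-yl)-1,3,3-trimethylcyclohex-1-ene | C#CCCC1=C(C)CCCC1(C)C | intermediate
3 | 2-[(3E)-4-iodo-3-methylbut-3-en-1-yl]-1,3,3-trimethylcyclohex-1-ene | CC1=C(CC/C(C)=C/I)C(C)(C)CCC1 | intermediate
4 | tert-butyl(but-3-yn-1-yloxy)dimethylsilane | C#CCCO[Si](C)(C)C(C)(C)C | starting material
5 | 2-(chloromethyl)-1,4-dimethoxybenzene | COc1ccc(OC)c(CCl)c1 | starting material
6 | tert-butyl{[(3E)-5-(2,5-dimethoxyphenyl)-3-methylpent-3-en-1-yl]oxy}dimethylsilane | CC(C)(C)[Si](C)(C)OCC/C(C)=C/Cc1cc(OC)ccc1OC | intermediate
7 | 2-[(2E)-5-bromo-3-methylpent-2-en-1-yl]-1,4-dimethoxybenzene | BrCC/C(C)=C/Cc1cc(OC)ccc1OC | intermediate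
8 | 2-[(2E,6E)-3,7-dimethyl-9-(2,6,6-trimethylcyclohex-1-en-1-yl)nona-2,6-dien-1-yl]-1,4-dimethoxybenzene | CC1=C(CC/C(C)=C/CC/C(C)=C/Cc2cc(OC)ccc2OC)C(C)(C)CCC1 | intermediate
9 | 2-[(2E,6E)-3,7-dimethyl-9-(2,6,6-trimethylcyclohex-1-en-1-yl)nona-2,6-dien-1-yl]cyclohexa-2,5-diene-1,4-dione | CC1=C(CC/C(C)=C/CC/C(C)=C/CC2=CC(=O)C=CC2=O)C(C)(C)CCC1 | intermediate
10 | jaspaquinol | CC1=C(CC/C(C)=C/CC/C(C)=C/Cc2cc(O)ccc2O)C(C)(C)CCC1 | target

## Summary

Total steps: 7. Longest linear sequence: 5 (1 → 2 → 3 → 8 → 9 → 10, or 4 → 6 → 7 → 8 → 9 → 10).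

Steps most likely to fail, each with a fallback that changes the approach:

- **Step 5 (sp3–sp2 union).** Risks are Wurtz coupling during Grignard formation, β-hydride elimination and E/Z erosion. Fallback: switch to a linear iterative alkyne route. Couple 3 with 4-(trimethylsilyl)but-3-yn-1-ylzinc bromide, desilylate (K2CO3/MeOH), then run the methylalumination/Ni-benzylation with 5 on the resulting C18 enyne. This makes the ArCH2–C2' bond last and removes the functionalised homoallyl organometallic.
- **Step 3 (one-pot methylalumination/Ni benzylation).** Risks are Lewis-acid-induced self-condensation of the electron-rich benzyl chloride and competing methyl transfer. Fallback: reverse the polarity. Quench the alane with I2 to give (E)-TBSOCH2CH2C(Me)=CHI and couple it under Pd catalysis with 2,5-dimethoxybenzylzinc chloride (from 5 and Zn dust).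
- **Step 6 (CAN oxidation).** Risks are biquinone formation and over-oxidation of the skipped polyene. Fallback: change the protecting group strategy. Use 2,5-bis(methoxymethoxy)benzyl chloride (from 2,5-dihydroxybenzaldehyde) in step 3 and finish with one mild acid deprotection (HCl/MeOH), which gives 10 directly with no oxidation/reduction.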